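Counted in starting material units, a closed flask holds what was charged, so whatever leaves the pool of starting material, target and isomer of the product stands as self-condensation product.

    target ⇌ isomer of the product (K1 = 7.0, k1 = 0.114 min⁻¹)
    starting material ⇌ target (K2 = 0.25, k2 = 2.24 min⁻¹)
    2 starting material → self-condensation product (k3 = 0.888 L mol⁻¹ min⁻¹)
    isomer of the product ⇌ starting material (k4 = 0.174 min⁻¹)

| flask | starting material | time |
|---|---|---|
| zeta | 0.10 M | 1.0 h |
| eta | 0.30 M | 1.0 h |
| gamma | 1.0 M | 1.0 h |
| epsilon | 2.5 M | 1.0 h |

- percent here means starting material units held: one self-condensation product counts as two
- where a step has two of a species, its rate is k times that concentration squared, and two are used at each turn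
- "hardly changes" means that all values lie within two and a half points (for a concentration: within two and a half percent of the largest)
- run time (zeta): 1.0 h

- [target] at the end for zeta, eta, gamma, epsilon, in this order
- the shape of the row from first to last (rises, then falls / rises all the way / hardly changes / falls all the way / falls, then rises)

Does the pool keep fixed proportions? In zeta, starting material and target relax in 0.0619 min, faster than target and isomer of the product at 0.0887 h, and that time is short against the 1.0 h run. These first-order times do not depend on the charge and are shorter than the run, so the pool can be reckoned as one resting state in its equilibrium proportions. Starting material is then 0.333 of it, a third, and target is 0.0833 of it.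

How fast does the pool fall? Self-condensation takes two starting material at each turn, and starting material is a fixed part of the pool, so the pool falls in second order. Its pool constant, twice the self-condensation constant times the square of that fraction, is 0.197 L mol⁻¹ min⁻¹. The reciprocal of the pool therefore climbs in a straight line from the reciprocal of the charge.

How much of the charge survives in the answer? The forgetting charge, the reciprocal of the pool constant times the time, is 0.0845 M. Every charge here is larger than it, so the line leaves each flask less than half of its pool. The line gives target at 0.00382 M, 0.00549 M, 0.00649 M and 0.00681 M, a row that rises all the way and levels toward 0.00704 M. In epsilon the first half-life by self-condensation, 0.225 min, is shorter than the 5.32 min relaxation of target and isomer of the product, so the early proportions there stray from this picture.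

The forecast, whose figures differ from this line, gives 0.00356 M, 0.00529 M, 0.00661 M and 0.00733 M, a row that rises all the way, and says that “self-condensation erases the starting concentration”.

The flasks end at 0.00359 M, 0.00526 M, 0.00658 M and 0.00725 M, and the row rises all the way. In zeta at 1.00 h, starting material, target and isomer of the product stand at 14.3%, 3.59% and 26.3%, a pool of 44.2%, where the forgetting charge gives 45.8%. For epsilon at 10.0 h the forgetting charge is 0.00846 M, which puts target at 0.0281% of the charge, and the flask holds 0.0290%.

(The constants were drawn at random within sensible limits; the flask was simulated.)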